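The C1–C9 bond of ring B is the disconnection on which everything rests: the tertiary carbinol C1 lies next to the bridging C9 ketone, an α-ketol that an intramolecular crossed benzoin forms directly. In one operation a chiral triazolium carbene converts the C9 aldehyde of an acyclic (Z)-keto aldehyde into an acyl-anion equivalent, closes ring B onto the C1 enone carbonyl and sets C1. The precursor carries C2–C4 with nitrogen from an L-aspartate-derived lactone, the C6 silyl ether from an asymmetric allylation, and the C7=C8 cis-alkene from Lindlar reduction of an ynone; C4 stays a silyl ether so that only one aldehyde is present. A chelated C4–C5 aldol then closes ring A before deprotection, acylation and directed epoxidation.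

Key step: step 8

Remarks on the chemistry (assumptions):
- Locants C1–C9 are those of the bicyclo[3.3.1]nonane core: C1 hydroxylated bridgehead, C2 methylene, C3 N-bearing, C4 carbinol, C5 bridgehead CH, C6 carbinol, C7/C8 epoxide, C9 bridging ketone; bicyclic names use these locants.
- The (Z)-enone is made from an alkyne and not from a furan, so that no free cis-γ-hydroxy enone (which would cyclodehydrate to a furan) and no acyl reduction beside the enone occur on the way to 13.
- Unisolated intermediates are numbered when they persist between two separate reagent additions; transient catalyst- or metal-bound species inside one operation are described in the Why line only.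
- The (5aS,10bR) antipode of the aminoindanol triazolium salt is assumed to be matched to the 6S substrate; if a trial shows otherwise, its commercial enantiomer is used with nothing else changed.
- Lactone 1 and the (−)-B-allyldiisopinocampheylborane solution are assumed to be purchased.
- Aldehyde 16 is written in its open form; it should rest largely as the five-membered lactol with the C1 hydroxyl and react through the open form.

Step 1
Reactants: 1 tert-butyl N-[(3S)-5-oxooxolan-3-yl]carbamate [(S)-3-(Boc-amino)-γ-butyrolactone]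
Product: 2 tert-butyl N-[(2S)-1-hydroxy-4-[methoxy(methyl)amino]-4-oxobutan-2-yl]carbamate
Conditions: MeNH(OMe)·HCl, Me3Al, CH2Cl2, 0 °C to rt; Rochelle-salt work-up
Reagents that add atoms: N,O-dimethylhydroxylamine hydrochloride, CNOC.Cl
Why: Weinreb aminolysis of a γ-lactone by the aluminium amide opens the ring at the acyl carbon only, so the carbamate and the C3 stereocentre (from L-aspartate) stay untouched and the future C1 carbonyl is installed as a Weinreb amide.

Step 2
Reactants: 2 tert-butyl N-[(2S)-1-hydroxy-4-[methoxy(methyl)amino]-4-oxobutan-2-yl]carbamate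
Product: 3 tert-butyl N-[(2S)-4-[methoxy(methyl)amino]-4-oxo-1-(triethylsilyloxy)butan-2-yl]carbamate
Conditions: TESCl, imidazole, CH2Cl2, 0 °C
Reagents that add atoms: chlorotriethylsilane, CC[Si](Cl)(CC)CC
Why: Imidazole-promoted O-silylation of the primary alcohol is selective over the carbamate N–H, prevents relactonisation and masks C4 as an ether that can later be cleaved beside a secondary TBS ether.

Step 3
Reactants: 4 3-(trimethylsilyl)prop-2-ynal
Product: 6 (3S)-1-(trimethylsilyl)hex-5-en-1-yn-3-ol, via diisopinocampheylborinate ester 5 (not isolated)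
Conditions: (−)-Ipc2B(allyl) (1 M in pentane), Et2O, −78 °C; then NaBO3·4H2O, THF/H2O, rt
Reagents that add atoms: (−)-B-allyldiisopinocampheylborane, C=CCB([C@@H]1C[C@@H]2C[C@H]([C@H]1C)C2(C)C)[C@@H]1C[C@@H]2C[C@H]([C@H]1C)C2(C)C
Why: Brown asymmetric allylboration through a closed chair transition state, in which the reagent derived from (+)-α-pinene attacks the Si face of the ynal and should set the C6 carbinol as (S); the mild perborate oxidation releases the alcohol without cleaving the alkynylsilane.

Step 4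
Reactants: 6 (3S)-1-(trimethylsilyl)hex-5-en-1-yn-3-ol
Product: 8 (3S)-3-(tert-butyldimethylsilyloxy)hex-5-en-1-yne, via bis-silylated enyne 7 (not isolated)
Conditions: TBSCl, imidazole, DMF, rt; then MeOH, K2CO3 (excess), rt
Reagents that add atoms: tert-butylchlorodimethylsilane, CC(C)(C)[Si](C)(C)Cl
Why: Imidazole-mediated O-silylation followed in the same flask by carbonate/methanol protodesilylation of the alkynyl C–Si bond, which leaves the secondary TBS ether and the stereocentre untouched.

Step 5
Reactants: 8 (3S)-3-(tert-butyldimethylsilyloxy)hex-5-en-1-yne (2.3 equiv, excess recovered); 3 tert-butyl N-[(2S)-4-[methoxy(methyl)amino]-4-oxo-1-(triethylsilyloxy)butan-2-yl]carbamate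
Product: 10 tert-butyl N-[(2S,7S)-7-(tert-butyldimethylsilyloxy)-4-oxo-1-(triethylsilyloxy)dec-9-en-5-yn-2-yl]carbamate, via lithium acetylide 9 (not isolated)
Conditions: n-BuLi, THF, −78 °C; then 3, −78 to −20 °C; aq. NH4Cl
Reagents that add atoms: none
Why: Weinreb ketone synthesis, in which the acetylide adds once because the chelated tetrahedral adduct survives until the quench (the first equivalent only deprotonates the carbamate), forming the C1–C8 bond and the ynone without touching C3 or C6.

Step 6
Reactants: 10 tert-butyl N-[(2S,7S)-7-(tert-butyldimethylsilyloxy)-4-oxo-1-(triethylsilyloxy)dec-9-en-5-yn-2-yl]carbamate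
Product: 12 tert-butyl N-[(2S,7S)-7-(tert-butyldimethylsilyloxy)-4,9-dioxo-1-(triethylsilyloxy)non-5-yn-2-yl]carbamate, via ozonide 11 (not isolated)
Conditions: O3, CH2Cl2, −78 °C (Sudan III end point); then Me2S, −78 °C to rt
Reagents that add atoms: ozone, [O-][O+]=O
Why: Chemoselective ozonolysis, since the monosubstituted alkene is far more electron-rich than the conjugated ynone triple bond; reduction of the ozonide with the weakly nucleophilic sulfide gives the C9 aldehyde without a free C9 alcohol and without phosphine addition to the ynone.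

Step 7
Reactants: 12 tert-butyl N-[(2S,7S)-7-(tert-butyldimethylsilyloxy)-4,9-dioxo-1-(triethylsilyloxy)non-5-yn-2-yl]carbamate
Product: 13 tert-butyl N-[(2S,5Z,7S)-7-(tert-butyldimethylsilyloxy)-4,9-dioxo-1-(triethylsilyloxy)non-5-en-2-yl]carbamate
Conditions: H2 (1 atm), Lindlar catalyst (Pd/CaCO3, Pb-poisoned), quinoline, EtOAc, 0 °C, stopped after one equivalent
Reagents that add atoms: none
Why: Lindlar semi-hydrogenation delivers both hydrogens to one face of the alkyne on the poisoned palladium surface and should give the (Z)-enone, with quinoline suppressing over-reduction and the aldehyde, carbamate and silyl ethers inert.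

Step 8
Reactants: 13 tert-butyl N-[(2S,5Z,7S)-7-(tert-butyldimethylsilyloxy)-4,9-dioxo-1-(triethylsilyloxy)non-5-en-2-yl]carbamate
Product: 14 tert-butyl N-[(2S)-1-[(1S,4S)-4-(tert-butyldimethylsilyloxy)-1-hydroxy-6-oxocyclohex-2-en-1-yl]-3-(triethylsilyloxy)propan-2-yl]carbamate
Conditions: (5aS,10bR)-aminoindanol-derived N-pentafluorophenyl triazolium tetrafluoroborate (15 mol %), Et3N (15 mol %), toluene (0.02 M), rt
Reagents that add atoms: none
Why: The free carbene adds to the only aldehyde of 13 (C9) and proton transfer gives the Breslow enaminol, an acyl-anion equivalent that attacks the C1 ketone carbonyl and, after proton transfer and loss of the carbene, leaves the C1–C9 bond and the tertiary α-ketol. This is the intramolecular aldehyde–ketone crossed benzoin reaction known with chiral triazolium carbenes. Ring B closes in the 6-exo-trig mode onto the C=O of the enone. C1, the one new stereocentre, is set by the chiral pocket of the carbene choosing the ketone face, reinforced by a half-chair transition state in which the C6 silyloxy group and the C2 side chain are both pseudo-equatorial, which should place the new hydroxyl cis to C6–OTBS (1S). The step needs 1,2-attack at the ketone with the aldehyde as the sole donor: a Stetter closure onto C7 would require a four-membered ring, the cis C7=C8 alkene holds C9 within reach of C1, C4 is kept as a silyl ether so that no second aldehyde competes, and the weak base at high dilution limits β-elimination and intermolecular coupling.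

Step 9
Reactants: 14 tert-butyl N-[(2S)-1-[(1S,4S)-4-(tert-butyldimethylsilyloxy)-1-hydroxy-6-oxocyclohex-2-en-1-yl]-3-(triethylsilyloxy)propan-2-yl]carbamate
Product: 15 tert-butyl N-[(2S)-1-hydroxy-3-[(1S,4S)-4-(tert-butyldimethylsilyloxy)-1-hydroxy-6-oxocyclohex-2-en-1-yl]propan-2-yl]carbamate
Conditions: PPTS (0.2 equiv), MeOH/CH2Cl2 (1:1), 0 °C
Reagents that add atoms: none
Why: Acid-catalysed methanolysis of silyl ethers cleaves the unhindered primary TES ether much faster than the secondary TBS ether, and the tertiary ketol and carbamate are inert to pyridinium tosylate.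

Step 10
Reactants: 15 tert-butyl N-[(2S)-1-hydroxy-3-[(1S,4S)-4-(tert-butyldimethylsilyloxy)-1-hydroxy-6-oxocyclohex-2-en-1-yl]propan-2-yl]carbamate
Product: 16 tert-butyl N-[(2S)-1-oxo-3-[(1S,4S)-4-(tert-butyldimethylsilyloxy)-1-hydroxy-6-oxocyclohex-2-en-1-yl]propan-2-yl]carbamate
Conditions: IBX (1.5 equiv), DMSO, rt
Reagents that add atoms: none
Why: IBX oxidation of the primary alcohol is base-free, so the N-Boc α-amino aldehyde should form without epimerisation at C3; with 1,4-diols this oxidant is known to stop at the aldehyde/lactol level, and it leaves the tertiary hydroxyl alone.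

Step 11
Reactants: 16 tert-butyl N-[(2S)-1-oxo-3-[(1S,4S)-4-(tert-butyldimethylsilyloxy)-1-hydroxy-6-oxocyclohex-2-en-1-yl]propan-2-yl]carbamate
Product: 17 tert-butyl N-[(1S,3S,4R,5S,6R)-6-(tert-butyldimethylsilyloxy)-1,4-dihydroxy-9-oxobicyclo[3.3.1]non-7-en-3-yl]carbamate
Conditions: MgBr2·OEt2 (3 equiv), i-Pr2NEt (3 equiv), CH2Cl2, −20 to 0 °C
Reagents that add atoms: none
Why: Soft-enolisation intramolecular aldol, in which Mg(II) held by the C1–O/C9=O ketol acidifies C5–H (the only enolisable position) for the amine and the magnesium enolate adds to the C4 aldehyde through a closed chair with Mg bridging O9 and O4; the C4 hydroxyl should therefore emerge axial and syn to C9=O (4R), while the C1 tether forces the new C4–C5 bond onto the ring-B face anti to C6–OTBS (5S) and NHBoc sits equatorial.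

Step 12
Reactants: 17 tert-butyl N-[(1S,3S,4R,5S,6R)-6-(tert-butyldimethylsilyloxy)-1,4-dihydroxy-9-oxobicyclo[3.3.1]non-7-en-3-yl]carbamate
Product: 18 (1S,3S,4R,5R,6R)-3-amino-1,4,6-trihydroxybicyclo[3.3.1]non-7-en-9-one hydrochloride
Conditions: HCl (3 M in MeOH), 0 °C to rt
Reagents that add atoms: hydrogen chloride, Cl
Why: Acidolysis of the Boc carbamate and methanolysis of the secondary TBS ether occur in one operation, and the bridged ketone resists dehydration because both α-carbons are bridgeheads and cannot enolise.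

Step 13
Reactants: 19 hex-5-enoic acid
Product: 21 N-methoxy-N-methylhex-5-enamide, via 1-(hex-5-enoyl)imidazole 20 (not isolated)
Conditions: CDI, CH2Cl2, rt; then MeNH(OMe)·HCl, rt
Reagents that add atoms: N,O-dimethylhydroxylamine hydrochloride, CNOC.Cl
Why: Carbonyldiimidazole activation gives the acyl imidazole, which acylates the hydroxylamine to the Weinreb amide; the terminal alkene is a spectator.

Step 14
Reactants: 21 N-methoxy-N-methylhex-5-enamide
Product: 22 undec-1-en-6-one
Conditions: n-C5H11MgBr, THF, 0 °C; aq. NH4Cl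
Reagents that add atoms: pentylmagnesium bromide, CCCCC[Mg]Br
Why: Weinreb ketone synthesis, the chelated tetrahedral intermediate preventing a second Grignard addition.

Step 15
Reactants: 22 undec-1-en-6-one
Product: 23 (2E)-7-oxododec-2-enoic acid
Conditions: acrylic acid (3 equiv), Hoveyda–Grubbs II catalyst (5 mol %), CH2Cl2, 40 °C
Reagents that add atoms: acrylic acid, C=CC(=O)O
Why: Olefin cross-metathesis between a terminal alkene and the electron-poor acrylic acid is selective for the cross product and thermodynamically for the (E)-enoic acid, and the ketone is tolerated.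

Step 16
Reactants: 18 (1S,3S,4R,5R,6R)-3-amino-1,4,6-trihydroxybicyclo[3.3.1]non-7-en-9-one hydrochloride; 23 (2E)-7-oxododec-2-enoic acid
Product: 24 (2E)-N-[(1S,3S,4R,5R,6R)-1,4,6-trihydroxy-9-oxobicyclo[3.3.1]non-7-en-3-yl]-7-oxododec-2-enamide
Conditions: EDC·HCl, HOBt, i-Pr2NEt, DMF, 0 °C to rt
Reagents that add atoms: none
Why: Carbodiimide/HOBt amide coupling, in which the liberated primary amine is far more nucleophilic than the tertiary and two axial secondary hydroxyls, so N-acylation should be selective without hydroxyl protection.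

Step 17
Reactants: 24 (2E)-N-[(1S,3S,4R,5R,6R)-1,4,6-trihydroxy-9-oxobicyclo[3.3.1]non-7-en-3-yl]-7-oxododec-2-enamide
Product: 25 (2E)-N-[(1S,3S,4R,5S,6S,7S,8S)-7,8-epoxy-1,4,6-trihydroxy-9-oxobicyclo[3.3.1]nonan-3-yl]-7-oxododec-2-enamide
Conditions: VO(acac)2 (10 mol %), t-BuOOH (in decane), CH2Cl2, 0 °C to rt
Reagents that add atoms: tert-butyl hydroperoxide, CC(C)(C)OO
Why: Vanadium-catalysed hydroxyl-directed epoxidation, in which the vanadate ester of the pseudo-axial C6 and the C1 allylic hydroxyls delivers oxygen to the C7=C8 face syn to both, which is also the convex face of the bicycle (7S,8S); the electron-poor enamide alkene and the ketones do not react.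

Compound list
1 | tert-butyl N-[(3S)-5-oxooxolan-3-yl]carbamate | CC(C)(C)OC(=O)N[C@@H]1COC(=O)C1 | starting material
2 | tert-butyl N-[(2S)-1-hydroxy-4-[methoxy(methyl)amino]-4-oxobutan-2-yl]carbamate | CC(C)(C)OC(=O)N[C@H](CO)CC(=O)N(C)OC | intermediate
3 | tert-butyl N-[(2S)-4-[methoxy(methyl)amino]-4-oxo-1-(triethylsilyloxy)butan-2-yl]carbamate | CC(C)(C)OC(=O)N[C@H](CO[Si](CC)(CC)CC)CC(=O)N(C)OC | intermediate
4 | 3-(trimethylsilyl)prop-2-ynal | C[Si](C)(C)C#CC=O | starting material
5 | bis[(−)-isopinocampheyl]borinate ester of (3S)-1-(trimethylsilyl)hex-5-en-1-yn-3-ol | C[Si](C)(C)C#C[C@@H](OB([C@@H]1C[C@@H]2C[C@H]([C@H]1C)C2(C)C)[C@@H]1C[C@@H]2C[C@H]([C@H]1C)C2(C)C)CC=C | intermediate (not isolated)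
6 | (3S)-1-(trimethylsilyl)hex-5-en-1-yn-3-ol | C[Si](C)(C)C#C[C@@H](O)CC=C | intermediate
7 | (3S)-3-(tert-butyldimethylsilyloxy)-1-(trimethylsilyl)hex-5-en-1-yne | C[Si](C)(C)C#C[C@@H](O[Si](C)(C)C(C)(C)C)CC=C | intermediate (not isolated)
8 | (3S)-3-(tert-butyldimethylsilyloxy)hex-5-en-1-yne | C#C[C@@H](O[Si](C)(C)C(C)(C)C)CC=C | intermediate
9 | lithium acetylide of 8, [(3S)-3-(tert-butyldimethylsilyloxy)hex-5-en-1-yn-1-yl]lithium | [Li]C#C[C@@H](O[Si](C)(C)C(C)(C)C)CC=C | intermediate (not isolated)
10 | tert-butyl N-[(2S,7S)-7-(tert-butyldimethylsilyloxy)-4-oxo-1-(triethylsilyloxy)dec-9-en-5-yn-2-yl]carbamate | CC(C)(C)OC(=O)N[C@H](CO[Si](CC)(CC)CC)CC(=O)C#C[C@@H](O[Si](C)(C)C(C)(C)C)CC=C | intermediate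
11 | 1,2,4-trioxolane (ozonide) of the terminal alkene of 10, mixture at the ring carbon | CC(C)(C)OC(=O)N[C@H](CO[Si](CC)(CC)CC)CC(=O)C#C[C@@H](O[Si](C)(C)C(C)(C)C)CC1OCOO1 | intermediate (not isolated)
12 | tert-butyl N-[(2S,7S)-7-(tert-butyldimethylsilyloxy)-4,9-dioxo-1-(triethylsilyloxy)non-5-yn-2-yl]carbamate | CC(C)(C)OC(=O)N[C@H](CO[Si](CC)(CC)CC)CC(=O)C#C[C@@H](O[Si](C)(C)C(C)(C)C)CC=O | intermediate
13 | tert-butyl N-[(2S,5Z,7S)-7-(tert-butyldimethylsilyloxy)-4,9-dioxo-1-(triethylsilyloxy)non-5-en-2-yl]carbamate (key-step precursor) | CC(C)(C)OC(=O)N[C@H](CO[Si](CC)(CC)CC)CC(=O)/C=C\[C@@H](O[Si](C)(C)C(C)(C)C)CC=O | intermediate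
14 | tert-butyl N-[(2S)-1-[(1S,4S)-4-(tert-butyldimethylsilyloxy)-1-hydroxy-6-oxocyclohex-2-en-1-yl]-3-(triethylsilyloxy)propan-2-yl]carbamate (ring B ketol, key-step product) | CC(C)(C)OC(=O)N[C@H](CO[Si](CC)(CC)CC)C[C@@]1(O)C(=O)C[C@H](O[Si](C)(C)C(C)(C)C)C=C1 | intermediate
15 | tert-butyl N-[(2S)-1-hydroxy-3-[(1S,4S)-4-(tert-butyldimethylsilyloxy)-1-hydroxy-6-oxocyclohex-2-en-1-yl]propan-2-yl]carbamate | CC(C)(C)OC(=O)N[C@H](CO)C[C@@]1(O)C(=O)C[C@H](O[Si](C)(C)C(C)(C)C)C=C1 | intermediate
16 | tert-butyl N-[(2S)-1-oxo-3-[(1S,4S)-4-(tert-butyldimethylsilyloxy)-1-hydroxy-6-oxocyclohex-2-en-1-yl]propan-2-yl]carbamate (open form; equilibrates with its C1–O lactol) | CC(C)(C)OC(=O)N[C@H](C=O)C[C@@]1(O)C(=O)C[C@H](O[Si](C)(C)C(C)(C)C)C=C1 | intermediate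
17 | tert-butyl N-[(1S,3S,4R,5S,6R)-6-(tert-butyldimethylsilyloxy)-1,4-dihydroxy-9-oxobicyclo[3.3.1]non-7-en-3-yl]carbamate | CC(C)(C)OC(=O)N[C@H]1C[C@@]2(O)C(=O)[C@H]([C@H](O[Si](C)(C)C(C)(C)C)C=C2)[C@H]1O | intermediate
18 | (1S,3S,4R,5R,6R)-3-amino-1,4,6-trihydroxybicyclo[3.3.1]non-7-en-9-one hydrochloride | Cl.N[C@H]1C[C@@]2(O)C(=O)[C@H]([C@H](O)C=C2)[C@H]1O | intermediate
19 | hex-5-enoic acid | C=CCCCC(=O)O | starting material
20 | 1-(hex-5-enoyl)imidazole | C=CCCCC(=O)n1ccnc1 | intermediate (not isolated)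
21 | N-methoxy-N-methylhex-5-enamide | C=CCCCC(=O)N(C)OC | intermediate
22 | undec-1-en-6-one | C=CCCCC(=O)CCCCC | intermediate
23 | (2E)-7-oxododec-2-enoic acid | CCCCCC(=O)CCC/C=C/C(=O)O | intermediate
24 | (2E)-N-[(1S,3S,4R,5R,6R)-1,4,6-trihydroxy-9-oxobicyclo[3.3.1]non-7-en-3-yl]-7-oxododec-2-enamide | CCCCCC(=O)CCC/C=C/C(=O)N[C@H]1C[C@@]2(O)C(=O)[C@H]([C@H](O)C=C2)[C@H]1O | intermediate
25 | (2E)-N-[(1S,3S,4R,5S,6S,7S,8S)-7,8-epoxy-1,4,6-trihydroxy-9-oxobicyclo[3.3.1]nonan-3-yl]-7-oxododec-2-enamide | CCCCCC(=O)CCC/C=C/C(=O)N[C@H]1C[C@@]2(O)C(=O)[C@H]([C@H](O)[C@@H]3O[C@@H]32)[C@H]1O | target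

Total step count: 17. Longest linear sequence: 12 steps (steps 3–12, 16 and 17, from aldehyde 4).

Steps most likely to fail

Step 8 (key step). The carbene or the amine may add reversibly to the enone and isomerise the Z-alkene to E, which moves C9 out of reach of C1. The β-silyloxy aldehyde may also lose silanol under base, or the preference for one ketone face may be weak. The fallback forms the C1–C9 bond reductively: keto aldehyde 13 would be treated with SmI2 in THF/t-BuOH at −78 °C, the aldehyde ketyl adding to the samarium-bound C1 ketone in a pinacol cyclisation to give tert-butyl N-[(2S)-1-[(1S,4S,6R)-4-(tert-butyldimethylsilyloxy)-1,6-dihydroxycyclohex-2-en-1-yl]-3-(triethylsilyloxy)propan-2-yl]carbamate F1. Its secondary C9 hydroxyl would then be oxidised under Parikh–Doering conditions (SO3·pyridine, DMSO, i-Pr2NEt), and the route is rejoined at ketol 14.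

Step 11. The aldehyde may stay locked as its lactol, C3 of the α-amino aldehyde may epimerise, the C9 enolate may expel silyloxide from C6, or C4 may equilibrate through retro-aldol. The fallback caps the C1 hydroxyl and uses a preformed lithium enolate. Ketol 14 would be silylated at the tertiary hydroxyl (TESOTf, 2,6-lutidine, CH2Cl2, −78 °C) to the bis-TES ether tert-butyl N-[(2S)-1-[(1S,4S)-4-(tert-butyldimethylsilyloxy)-6-oxo-1-(triethylsilyloxy)cyclohex-2-en-1-yl]-3-(triethylsilyloxy)propan-2-yl]carbamate F2. Direct Swern oxidation, which converts only the primary TES ether, would give the lactol-free aldehyde tert-butyl N-[(2S)-1-oxo-3-[(1S,4S)-4-(tert-butyldimethylsilyloxy)-6-oxo-1-(triethylsilyloxy)cyclohex-2-en-1-yl]propan-2-yl]carbamate F3. LiHMDS (2.2 equiv, THF, −78 °C, the first equivalent on N–H) should then close ring A through the lithium-chelated chair to tert-butyl N-[(1S,3S,4R,5S,6R)-6-(tert-butyldimethylsilyloxy)-4-hydroxy-9-oxo-1-(triethylsilyloxy)bicyclo[3.3.1]non-7-en-3-yl]carbamate F4. The conditions of step 12 remove all silyl groups and Boc, and the route is rejoined at 18.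

Step 7. The conjugated alkyne may be over-reduced to the saturated ketone, or the Z-enone may isomerise to E on the catalyst or on silica. The fallback reduces the alkyne at the alcohol oxidation level. Ynone 10 would undergo Luche reduction (NaBH4, CeCl3·7H2O, MeOH, −78 °C) to tert-butyl N-[(2S,7S)-7-(tert-butyldimethylsilyloxy)-4-hydroxy-1-(triethylsilyloxy)dec-9-en-5-yn-2-yl]carbamate F5, whose C1 epimers are inconsequential. Lindlar semi-hydrogenation of the propargylic alcohol would give tert-butyl N-[(2S,5Z,7S)-7-(tert-butyldimethylsilyloxy)-4-hydroxy-1-(triethylsilyloxy)deca-5,9-dien-2-yl]carbamate F6, and buffered Dess–Martin oxidation tert-butyl N-[(2S,5Z,7S)-7-(tert-butyldimethylsilyloxy)-4-oxo-1-(triethylsilyloxy)deca-5,9-dien-2-yl]carbamate F7. Lemieux–Johnson cleavage of the electron-rich terminal alkene (OsO4 cat., NaIO4, 2,6-lutidine, dioxane/H2O) beside the electron-poor enone would then return the route to 13.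

Further compounds
F1 | step 8 | tert-butyl N-[(2S)-1-[(1S,4S,6R)-4-(tert-butyldimethylsilyloxy)-1,6-dihydroxycyclohex-2-en-1-yl]-3-(triethylsilyloxy)propan-2-yl]carbamate | CC(C)(C)OC(=O)N[C@H](CO[Si](CC)(CC)CC)C[C@@]1(O)[C@H](O)C[C@H](O[Si](C)(C)C(C)(C)C)C=C1
F2 | step 11 | tert-butyl N-[(2S)-1-[(1S,4S)-4-(tert-butyldimethylsilyloxy)-6-oxo-1-(triethylsilyloxy)cyclohex-2-en-1-yl]-3-(triethylsilyloxy)propan-2-yl]carbamate | CC(C)(C)OC(=O)N[C@H](CO[Si](CC)(CC)CC)C[C@@]1(O[Si](CC)(CC)CC)C(=O)C[C@H](O[Si](C)(C)C(C)(C)C)C=C1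
F3 | step 11 | tert-butyl N-[(2S)-1-oxo-3-[(1S,4S)-4-(tert-butyldimethylsilyloxy)-6-oxo-1-(triethylsilyloxy)cyclohex-2-en-1-yl]propan-2-yl]carbamate | CC(C)(C)OC(=O)N[C@H](C=O)C[C@@]1(O[Si](CC)(CC)CC)C(=O)C[C@H](O[Si](C)(C)C(C)(C)C)C=C1
F4 | step 11 | tert-butyl N-[(1S,3S,4R,5S,6R)-6-(tert-butyldimethylsilyloxy)-4-hydroxy-9-oxo-1-(triethylsilyloxy)bicyclo[3.3.1]non-7-en-3-yl]carbamate | CC(C)(C)OC(=O)N[C@H]1C[C@@]2(O[Si](CC)(CC)CC)C(=O)[C@H]([C@H](O[Si](C)(C)C(C)(C)C)C=C2)[C@H]1O
F5 | step 7 | tert-butyl N-[(2S,7S)-7-(tert-butyldimethylsilyloxy)-4-hydroxy-1-(triethylsilyloxy)dec-9-en-5-yn-2-yl]carbamate (C4 epimers) | CC(C)(C)OC(=O)N[C@H](CO[Si](CC)(CC)CC)CC(O)C#C[C@@H](O[Si](C)(C)C(C)(C)C)CC=C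
F6 | step 7 | tert-butyl N-[(2S,5Z,7S)-7-(tert-butyldimethylsilyloxy)-4-hydroxy-1-(triethylsilyloxy)deca-5,9-dien-2-yl]carbamate (C4 epimers) | CC(C)(C)OC(=O)N[C@H](CO[Si](CC)(CC)CC)CC(O)/C=C\[C@@H](O[Si](C)(C)C(C)(C)C)CC=C
F7 | step 7 | tert-butyl N-[(2S,5Z,7S)-7-(tert-butyldimethylsilyloxy)-4-oxo-1-(triethylsilyloxy)deca-5,9-dien-2-yl]carbamate | CC(C)(C)OC(=O)N[C@H](CO[Si](CC)(CC)CC)CC(=O)/C=C\[C@@H](O[Si](C)(C)C(C)(C)C)CC=C
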